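**Plan**

- Feature: in the ten-membered ring (germacrane numbering) the C4–C5 oxirane and the C10 oxygen beside the C1 ketone are the oxidation products of two ring-trans alkenes, C4=C5 and a C1=C10 enol ether. O10 is syn-1,3 to O8, so one silicon atom can join O8 to the C1 enol oxygen before the oxidation and to O10 after it.
- Retrosynthesis: cut the C13–O ether and the two acetyl C–O bonds; then C4–O, C5–O and C10–O together (peracid); then the Si–O bonds; then C2–C3 (ring), C1–C2, C5–C6, C8–C9 and the C7–C8 and C11–C12 bonds of the butenolide.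
- Forward: butenolide ring from 2-butyne-1,4-diol, vinylmagnesium chloride and CO2; C8–C9 by methallylation; C5–C6 by vinylogous aldol with methacrolein; C1–C2 with a diazoacetate; ten-membered ring by zerovalent-palladium allylation at C2–C3; silylene ring; oxirane ring last.
- Stereochemistry: C8 from a Keck methallylation; C6 from a catalyst-controlled vinylogous Mukaiyama aldol; C4 and C5 from C6 (peracid anti to C7); C10 from C8 through the silicon bridge.

Key step: step 16

Remark: C10 (and C2 in 24 and 25) is carried as an inconsequential epimer mixture from step 6 until it becomes trigonal in step 15, and the sense of induction written for steps 4 and 7 rests on analogy, the mirror-image ligand or catalyst being the remedy if either adduct proves epimeric.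

**Route**

Step 1
Reactants: 1 2-butyne-1,4-diol
Product: 2 4-[(4-methoxybenzyl)oxy]but-2-yn-1-ol
Conditions: NaH (1 equiv), 1 (3 equiv), Bu4NI (cat.), THF/DMF, 0 °C to rt
Reagents that add atoms: 4-methoxybenzyl chloride COc1ccc(CCl)cc1
Why: Williamson ether synthesis; the threefold excess of the cheap diol keeps dialkylation low.

Step 2
Reactants: 2 4-[(4-methoxybenzyl)oxy]but-2-yn-1-ol; 3 vinylmagnesium chloride
Product: 6 3-{[(4-methoxybenzyl)oxy]methyl}-4-vinylfuran-2(5H)-one, via oxamagnesacycle 4 (not isolated), via hydroxy acid 5 (not isolated)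
Conditions: 3 (3.5 equiv), THF/toluene, 0 °C to reflux; CO2 (gas), −20 °C to rt; 1 M HCl
Reagents that add atoms: carbon dioxide O=C=O
Why: Hydroxyl-directed anti-carbomagnesiation of the propargylic alkoxide puts the vinyl group on the carbon next to the alkoxide and magnesium on the far carbon in a five-membered chelate, so carboxylation places the acid cis to CH2OH and acid work-up closes the butenolide.

Step 3
Reactants: 6 3-{[(4-methoxybenzyl)oxy]methyl}-4-vinylfuran-2(5H)-one
Product: 8 4-{[(4-methoxybenzyl)oxy]methyl}-5-oxo-2,5-dihydrofuran-3-carbaldehyde, via diol 7 (not isolated)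
Conditions: OsO4 (2 mol %), NaIO4 (4 equiv), 2,6-lutidine, dioxane/H2O 3:1, rt; used crude
Reagents that add atoms: osmium tetroxide O=[Os](=O)(=O)=O; sodium periodate [Na+].[O-]I(=O)(=O)=O (terminal oxidant that restores OsO4)
Why: Lemieux–Johnson cleavage, in which OsO4 dihydroxylates the monosubstituted vinyl group, leaves the tetrasubstituted ester-conjugated ring alkene, and periodate cleaves diol 7 as it forms.

Step 4
Reactants: 8 4-{[(4-methoxybenzyl)oxy]methyl}-5-oxo-2,5-dihydrofuran-3-carbaldehyde; 9 tributyl(2-methylallyl)stannane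
Product: 10 (S)-4-(1-hydroxy-3-methylbut-3-en-1-yl)-3-{[(4-methoxybenzyl)oxy]methyl}furan-2(5H)-one
Conditions: (S)-BINOL (20 mol %), Ti(OiPr)4 (10 mol %), 4 Å MS, CH2Cl2, −20 °C; aq. NaHCO3
Reagents that add atoms: none
Why: Keck asymmetric allylation, in which the titanium–(S)-BINOL Lewis acid should direct the methallyl group to the aldehyde face that gives 8S, as it does with aryl and α,β-unsaturated aldehydes, under neutral conditions that spare the base-sensitive butenolide.

Step 5
Reactants: 10 (S)-4-(1-hydroxy-3-methylbut-3-en-1-yl)-3-{[(4-methoxybenzyl)oxy]methyl}furan-2(5H)-one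
Product: 11 (S)-4-[1-(tert-butyldimethylsilyloxy)-3-methylbut-3-en-1-yl]-3-{[(4-methoxybenzyl)oxy]methyl}furan-2(5H)-one
Conditions: TBSCl, imidazole, DMF, rt
Reagents that add atoms: tert-butyldimethylsilyl chloride CC(C)(C)[Si](C)(C)Cl
Why: Standard silylation of the secondary alcohol, which must stay masked until the ring ketone is in place because a free C8 hydroxyl would add to C1.

Step 6
Reactants: 11 (S)-4-[1-(tert-butyldimethylsilyloxy)-3-methylbut-3-en-1-yl]-3-{[(4-methoxybenzyl)oxy]methyl}furan-2(5H)-one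
Product: 13 4-[(1S)-1-(tert-butyldimethylsilyloxy)-4-hydroxy-3-methylbutyl]-3-{[(4-methoxybenzyl)oxy]methyl}furan-2(5H)-one (both C10 epimers), via alkylborane 12 (not isolated)
Conditions: 9-BBN (1.5 equiv), THF, 0 °C to rt; NaBO3·4H2O, THF/H2O, rt
Reagents that add atoms: 9-borabicyclo[3.3.1]nonane [H]B1C2CCCC1CCC2 (boron of 12 only); sodium perborate [Na+].[O-]OB=O (hydroxyl oxygen)
Why: Anti-Markovnikov hydroboration–oxidation, in which 9-BBN adds only to the 1,1-disubstituted alkene and perborate oxidises the borane without the alkaline peroxide that could epoxidise the butenolide.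

Step 7
Reactants: 13 4-[(1S)-1-(tert-butyldimethylsilyloxy)-4-hydroxy-3-methylbutyl]-3-{[(4-methoxybenzyl)oxy]methyl}furan-2(5H)-one; 14 methacrolein
Product: 16 (5S)-5-[(1R)-1-hydroxy-2-methylprop-2-en-1-yl]-4-[(1S)-1-(tert-butyldimethylsilyloxy)-3-methyl-4-(triethylsilyloxy)butyl]-3-{[(4-methoxybenzyl)oxy]methyl}furan-2(5H)-one (5R,6S,8S in germacrane numbering), via silyloxyfuran 15 (not isolated)
Conditions: TESOTf (2.3 equiv), Et3N (3 equiv), CH2Cl2, 0 °C; pentane, filtration; then 14 (1.5 equiv), SiCl4 (1.2 equiv), (S,S)-bisphosphoramide (5 mol %; pentane-1,5-diyl-linked bis-phosphoramide of N,N′-dimethyl-1,1′-binaphthyl-2,2′-diamine), iPr2NEt (10 mol %), CH2Cl2, −78 °C; aq. NaHCO3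
Reagents that add atoms: triethylsilyl trifluoromethanesulfonate CC[Si](CC)(CC)OS(=O)(=O)C(F)(F)F
Why: Vinylogous Mukaiyama aldol addition under Lewis base-activated SiCl4, in which the silyloxyfuran attacks through C6 because C11 is substituted, the open transition state gives the anti adduct, and the catalyst, chosen to leave the Si face of the aldehyde open, sets 5R and with it 6S against any bias from C8.

Step 8
Reactants: 16 the aldol adduct
Product: 17 methyl carbonate of 16 at the C5 hydroxyl
Conditions: ClCO2Me (3 equiv), pyridine (6 equiv), DMAP (5 mol %), CH2Cl2, 0 °C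
Reagents that add atoms: methyl chloroformate COC(Cl)=O
Why: Acylation of the secondary allylic alcohol with a chloroformate and pyridine, a base too weak to trigger elimination across the acidic C6–H bond, installs the leaving group for the allylation.

Step 9
Reactants: 17 the C5 methyl carbonate
Product: 18 C1 aldehyde (butenolide with the C5 carbonate, C8 silyl ether and a 3-methyl-4-oxobutyl terminus)
Conditions: (COCl)2 (3 equiv), DMSO (6 equiv), CH2Cl2, −78 to −30 °C; Et3N, −78 to −20 °C
Reagents that add atoms: none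
Why: Swern oxidation applied directly to the primary triethylsilyl ether, which the chlorosulfonium salt cleaves and oxidises while the secondary tert-butyldimethylsilyl ether, the carbonate and the benzyl ether remain.

Step 10
Reactants: 19 2-(trimethylsilyl)ethanol
Product: 20 2-(trimethylsilyl)ethyl bromoacetate
Conditions: bromoacetyl bromide (1.5 equiv), NaHCO3 (3 equiv), MeCN, 0 °C
Reagents that add atoms: bromoacetyl bromide BrCC(Br)=O
Why: Acylation of the alcohol by the acid bromide with bicarbonate as acid scavenger.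

Step 11
Reactants: 20 2-(trimethylsilyl)ethyl bromoacetate
Product: 22 2-(trimethylsilyl)ethyl diazoacetate, via alkylated ditosylhydrazine 21 (not isolated)
Conditions: N,N′-ditosylhydrazine (2 equiv), DBU (5 equiv), THF, 0 °C
Reagents that add atoms: N,N′-ditosylhydrazine Cc1ccc(cc1)S(=O)(=O)NNS(=O)(=O)c1ccc(C)cc1
Why: Fukuyama diazoacetate synthesis, in which N-alkylation of the hydrazine by the bromoacetate and base-induced loss of two sulfinate ions from 21 leave the diazo group.

Step 12
Reactants: 18 the C1 aldehyde; 22 2-(trimethylsilyl)ethyl diazoacetate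
Product: 23 2-(trimethylsilyl)ethyl β-keto ester (C1 ketone, C2 methylene, ester on C2)
Conditions: SnCl2 (20 mol %), CH2Cl2, rt
Reagents that add atoms: none
Why: Roskamp homologation, in which SnCl2-catalysed addition of the diazoacetate to the aldehyde followed by 1,2-hydride shift and loss of dinitrogen gives the β-keto ester without base.

Step 13
Reactants: 23 the acyclic β-keto ester carbonate
Product: 24 ten-membered β-keto ester, (4E,6R,8S)-8-(tert-butyldimethylsilyloxy)-13-(4-methoxybenzyloxy)-1-oxogermacra-4,7(11)-dien-12,6-olide bearing the 2-(trimethylsilyl)ethyl ester on C2 (C2 and C10 epimers)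
Conditions: Pd2(dba)3·CHCl3 (5 mol %, zerovalent palladium), dppe (12 mol %), THF, 65 °C, slow addition of 23 to a final 2 mM
Reagents that add atoms: none
Why: Intramolecular Tsuji–Trost allylic alkylation, in which zerovalent palladium ionises the carbonate, the released methoxide deprotonates the β-keto ester, and the C2 enolate attacks the unsubstituted C3 terminus of the syn π-allyl complex anti to palladium, closing the ten-membered ring (rather than the eight-membered one through C5) with the C3 and C6 ring bonds trans on C4=C5.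

Step 14
Reactants: 24 the ten-membered β-keto ester
Product: 27 (4E,6R,8S)-8-hydroxy-13-(4-methoxybenzyloxy)-1-oxogermacra-4,7(11)-dien-12,6-olide (C10 epimers), via keto acid 25 (not isolated), via silyl ether ketone 26 (not isolated)
Conditions: Bu4NF (4 equiv), AcOH (4 equiv), THF, 0 to 45 °C
Reagents that add atoms: none
Why: Fluoride cleaves the 2-(trimethylsilyl)ethyl ester by β-elimination, the β-keto acid 25 loses CO2 on warming and the silyl ether of 26 is cleaved in the same flask, with acetic acid buffering the fluoride to protect the C6 stereocentre.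

Step 15
Reactants: 27 the hydroxy ketone
Product: 28 (1(10)Z,4E,6R,8S)-1,8-(di-tert-butylsilanediyldioxy)-13-(4-methoxybenzyloxy)germacra-1(10),4,7(11)-trien-12,6-olide (ring-trans C1=C10 enol ether held in a seven-membered O8–Si–O1 ring)
Conditions: tBu2Si(OTf)2 (1.15 equiv, added slowly), Et3N (5 equiv), CH2Cl2, 0 to 40 °C
Reagents that add atoms: di-tert-butylsilyl bis(trifluoromethanesulfonate) CC(C)(C)[Si](OS(=O)(=O)C(F)(F)F)(OS(=O)(=O)C(F)(F)F)C(C)(C)C
Why: Silyl triflate–amine enolisation made intramolecular, in which the bis-triflate silylates O8 (reopening any transannular hemiketal form of 27), the remaining Si–OTf bond activates the C1 carbonyl through a seven-membered ring, and equilibrating deprotonation should favour the tetrasubstituted enol ether inside that ring, where C9 and the enol oxygen are necessarily cis, so both C10 epimers converge on one ring-trans isomer while the lactone carbonyl is out of reach of the tethered silicon.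

Step 16
Reactants: 28 the silylene-bridged dienol ether
Product: 30 (4R,5R,6S,8S,10R)-4,5-epoxy-8,10-(di-tert-butylsilanediyldioxy)-13-(4-methoxybenzyloxy)-1-oxogermacr-7(11)-en-12,6-olide, via bis-oxirane 29 (not isolated)
Conditions: mCPBA (2.3 equiv), NaHCO3 (6 equiv), CH2Cl2, −20 to 0 °C, then rt
Reagents that add atoms: 3-chloroperbenzoic acid OOC(=O)c1cccc(Cl)c1
Why: Two Prilezhaev oxygen transfers give bis-oxirane 29, whose silyloxy-oxirane opens at C1 to an oxocarbenium ion and passes silicon from O1 to the new C10 oxide, which is the Rubottom oxidation run together with the outer-face epoxidation known for (E,E)-germacradienolides. The C4–C5 oxirane closes by concerted syn addition of one oxygen atom across the alkene, and the six-membered O8–Si–O10 ring arises from the seven-membered one by the intramolecular O-to-O silyl shift. C10 is set by C8: the silicon bridge holds C9 cis to the enol oxygen, so the C2–C7 chain must cross the face of C1=C10 on which C7 leaves C8, and the peracid can only reach the opposite face, which places O10 syn to O8. C4 and C5 are set by C6: allylic 1,3-strain with the C4 methyl keeps H6 in the alkene plane, C7 and the rest of the ring cover one face, and oxygen arrives on the other, as in the oxidation of costunolide to parthenolide. The step needs the two electron-rich alkenes to react ahead of the butenolide alkene and of Baeyer–Villiger oxidation at C1, which the electron-poor C7=C11 bond, the limit of 2.3 equivalents and the bicarbonate buffer should secure.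

Step 17
Reactants: 30 the silylene-bridged epoxy ketone
Product: 31 (4R,5R,6S,8S,10R)-4,5-epoxy-8,10-dihydroxy-13-(4-methoxybenzyloxy)-1-oxogermacr-7(11)-en-12,6-olide
Conditions: HF·pyridine, pyridine, THF, 0 °C to rt
Reagents that add atoms: none
Why: Fluoride-induced cleavage of the dialkoxysilane under buffered, non-basic conditions that should leave the oxirane, the α-ketol and the benzyl ether untouched.

Step 18
Reactants: 31 the diol
Product: 32 (4R,5R,6S,8S,10R)-8,10-diacetoxy-4,5-epoxy-13-(4-methoxybenzyloxy)-1-oxogermacr-7(11)-en-12,6-olide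
Conditions: Ac2O (10 equiv), pyridine, DMAP (0.3 equiv), CH2Cl2, rt to 35 °C
Reagents that add atoms: acetic anhydride CC(=O)OC(C)=O
Why: DMAP-catalysed (Steglich-type) acetylation of the secondary hydroxyl and the tertiary α-ketol hydroxyl with a weak base, which avoids C6–H abstraction and the oxirane opening it would cause.

Step 19
Reactants: 32 the diacetate 4-methoxybenzyl ether
Product: 33 CNP0266633.2, (4R,5R,6S,8S,10R)-8,10-diacetoxy-4,5-epoxy-13-hydroxy-1-oxogermacr-7(11)-en-12,6-olide
Conditions: DDQ (1.5 equiv), CH2Cl2/pH 7 phosphate buffer 10:1, 0 °C to rt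
Reagents that add atoms: none
Why: Oxidative cleavage of the 4-methoxybenzyl ether by hydride abstraction with DDQ and hydrolysis of the resulting oxocarbenium ion under neutral conditions that tolerate oxirane, acetates and butenolide.

**Compound list**

1 | 2-butyne-1,4-diol | OCC#CCO | starting material
2 | 4-[(4-methoxybenzyl)oxy]but-2-yn-1-ol | OCC#CCOCc1ccc(OC)cc1 | intermediate
3 | vinylmagnesium chloride | C=C[Mg]Cl | starting material
4 | cyclic alkenylmagnesium alkoxide (3-ethenyl-4-{[(4-methoxybenzyl)oxy]methyl}-2,5-dihydro-1,2-oxamagnesole) | C=CC1=C(COCc2ccc(OC)cc2)[Mg]OC1 | intermediate (not isolated)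
5 | (Z)-3-(hydroxymethyl)-2-{[(4-methoxybenzyl)oxy]methyl}penta-2,4-dienoic acid | OC/C(C=C)=C(\C(O)=O)COCc1ccc(OC)cc1 | intermediate (not isolated)
6 | 3-{[(4-methoxybenzyl)oxy]methyl}-4-vinylfuran-2(5H)-one | C=CC1=C(COCc2ccc(OC)cc2)C(=O)OC1 | intermediate
7 | 4-(1,2-dihydroxyethyl)-3-{[(4-methoxybenzyl)oxy]methyl}furan-2(5H)-one (racemic) | OCC(O)C1=C(COCc2ccc(OC)cc2)C(=O)OC1 | intermediate (not isolated)
8 | 4-{[(4-methoxybenzyl)oxy]methyl}-5-oxo-2,5-dihydrofuran-3-carbaldehyde | O=CC1=C(COCc2ccc(OC)cc2)C(=O)OC1 | intermediate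
9 | tributyl(2-methylallyl)stannane | CCCC[Sn](CCCC)(CCCC)CC(C)=C | starting material
10 | (S)-4-(1-hydroxy-3-methylbut-3-en-1-yl)-3-{[(4-methoxybenzyl)oxy]methyl}furan-2(5H)-one | O=C1OCC([C@@H](O)CC(C)=C)=C1COCc1ccc(OC)cc1 | intermediate
11 | (S)-4-[1-(tert-butyldimethylsilyloxy)-3-methylbut-3-en-1-yl]-3-{[(4-methoxybenzyl)oxy]methyl}furan-2(5H)-one | O=C1OCC([C@@H](O[Si](C)(C)C(C)(C)C)CC(C)=C)=C1COCc1ccc(OC)cc1 | intermediate
12 | B-alkyl-9-borabicyclo[3.3.1]nonane from 11 (boron on C1, C10 epimers) | O=C1OCC([C@@H](O[Si](C)(C)C(C)(C)C)CC(C)CB2C3CCCC2CCC3)=C1COCc1ccc(OC)cc1 | intermediate (not isolated)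
13 | 4-[(1S)-1-(tert-butyldimethylsilyloxy)-4-hydroxy-3-methylbutyl]-3-{[(4-methoxybenzyl)oxy]methyl}furan-2(5H)-one (C10 epimers) | O=C1OCC([C@@H](O[Si](C)(C)C(C)(C)C)CC(C)CO)=C1COCc1ccc(OC)cc1 | intermediate
14 | methacrolein | CC(=C)C=O | starting material
15 | 2-(triethylsilyloxy)furan from 13, primary hydroxyl as triethylsilyl ether (C10 epimers) | CC[Si](CC)(CC)Oc1occ([C@@H](O[Si](C)(C)C(C)(C)C)CC(C)CO[Si](CC)(CC)CC)c1COCc1ccc(OC)cc1 | intermediate (not isolated)
16 | (5S)-5-[(1R)-1-hydroxy-2-methylprop-2-en-1-yl]-4-[(1S)-1-(tert-butyldimethylsilyloxy)-3-methyl-4-(triethylsilyloxy)butyl]-3-{[(4-methoxybenzyl)oxy]methyl}furan-2(5H)-one (C10 epimers) | C=C(C)[C@@H](O)[C@H]1OC(=O)C(COCc2ccc(OC)cc2)=C1[C@@H](O[Si](C)(C)C(C)(C)C)CC(C)CO[Si](CC)(CC)CC | intermediate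
17 | C5 methyl carbonate of 16 | C=C(C)[C@@H](OC(=O)OC)[C@H]1OC(=O)C(COCc2ccc(OC)cc2)=C1[C@@H](O[Si](C)(C)C(C)(C)C)CC(C)CO[Si](CC)(CC)CC | intermediate
18 | C1 aldehyde from 17 | C=C(C)[C@@H](OC(=O)OC)[C@H]1OC(=O)C(COCc2ccc(OC)cc2)=C1[C@@H](O[Si](C)(C)C(C)(C)C)CC(C)C=O | intermediate
19 | 2-(trimethylsilyl)ethanol | C[Si](C)(C)CCO | starting material
20 | 2-(trimethylsilyl)ethyl bromoacetate | C[Si](C)(C)CCOC(=O)CBr | intermediate
21 | 2-(trimethylsilyl)ethyl N,N′-ditosylhydrazinoacetate | Cc1ccc(cc1)S(=O)(=O)NN(CC(=O)OCC[Si](C)(C)C)S(=O)(=O)c1ccc(C)cc1 | intermediate (not isolated)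
22 | 2-(trimethylsilyl)ethyl diazoacetate | C[Si](C)(C)CCOC(=O)C=[N+]=[N-] | intermediate
23 | acyclic 2-(trimethylsilyl)ethyl β-keto ester with C5 carbonate (5R,6S,8S; C10 epimers) | C=C(C)[C@@H](OC(=O)OC)[C@H]1OC(=O)C(COCc2ccc(OC)cc2)=C1[C@@H](O[Si](C)(C)C(C)(C)C)CC(C)C(=O)CC(=O)OCC[Si](C)(C)C | intermediate
24 | ten-membered β-keto ester (4E,6R,8S; C2 and C10 epimers) | CC(C)(C)[Si](C)(C)O[C@H]1CC(C)C(=O)C(C(=O)OCC[Si](C)(C)C)C/C(C)=C/[C@H]2OC(=O)C(COCc3ccc(OC)cc3)=C12 | intermediate
25 | ten-membered β-keto acid (4E,6R,8S) | CC(C)(C)[Si](C)(C)O[C@H]1CC(C)C(=O)C(C(O)=O)C/C(C)=C/[C@H]2OC(=O)C(COCc3ccc(OC)cc3)=C12 | intermediate (not isolated)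
26 | ten-membered ketone, C8 silyl ether (4E,6R,8S) | CC(C)(C)[Si](C)(C)O[C@H]1CC(C)C(=O)CC/C(C)=C/[C@H]2OC(=O)C(COCc3ccc(OC)cc3)=C12 | intermediate (not isolated)
27 | (4E,6R,8S)-8-hydroxy-13-(4-methoxybenzyloxy)-1-oxogermacra-4,7(11)-dien-12,6-olide (C10 epimers) | O[C@H]1CC(C)C(=O)CC/C(C)=C/[C@H]2OC(=O)C(COCc3ccc(OC)cc3)=C12 | intermediate
28 | (1(10)Z,4E,6R,8S)-1,8-(di-tert-butylsilanediyldioxy)-13-(4-methoxybenzyloxy)germacra-1(10),4,7(11)-trien-12,6-olide | CC(C)(C)[Si]3(C(C)(C)C)O[C@H]1C/C(C)=C(O3)/CC/C(C)=C/[C@H]2OC(=O)C(COCc4ccc(OC)cc4)=C12 | intermediate (key-step precursor)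
29 | 1,10:4,5-bis-oxirane of 28, both oxygens on the outer faces | CC(C)(C)[Si]3(C(C)(C)C)O[C@H]1C[C@@]4(C)O[C@]4(O3)CC[C@@]2(C)O[C@@H]2[C@H]2OC(=O)C(COCc5ccc(OC)cc5)=C12 | intermediate (not isolated)
30 | (4R,5R,6S,8S,10R)-4,5-epoxy-8,10-(di-tert-butylsilanediyldioxy)-13-(4-methoxybenzyloxy)-1-oxogermacr-7(11)-en-12,6-olide | CC(C)(C)[Si]3(C(C)(C)C)O[C@H]1C[C@@](C)(O3)C(=O)CC[C@@]2(C)O[C@@H]2[C@H]2OC(=O)C(COCc4ccc(OC)cc4)=C12 | intermediate (key-step product)
31 | (4R,5R,6S,8S,10R)-4,5-epoxy-8,10-dihydroxy-13-(4-methoxybenzyloxy)-1-oxogermacr-7(11)-en-12,6-olide | O[C@H]1C[C@@](C)(O)C(=O)CC[C@@]2(C)O[C@@H]2[C@H]2OC(=O)C(COCc3ccc(OC)cc3)=C12 | intermediate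
32 | (4R,5R,6S,8S,10R)-8,10-diacetoxy-4,5-epoxy-13-(4-methoxybenzyloxy)-1-oxogermacr-7(11)-en-12,6-olide | CC(=O)O[C@H]1C[C@@](C)(OC(C)=O)C(=O)CC[C@@]2(C)O[C@@H]2[C@H]2OC(=O)C(COCc3ccc(OC)cc3)=C12 | intermediate
33 | CNP0266633.2 | CC(=O)O[C@H]1C[C@@](C)(OC(C)=O)C(=O)CC[C@@]2(C)O[C@@H]2[C@H]2OC(=O)C(CO)=C12 | target

**Count and risks**

Total step count: 19. Longest linear sequence: 17 (steps 1–9 and 12–19; steps 10–11 make the diazoacetate).

Step 13 (ring closure). The π-allyl complex sits next to the acidic C6–H, so loss of that proton to a dienyl butenolide, attack at C5, syn–anti isomerisation to the ring-cis alkene, or oligomerisation may outrun ten-membered ring closure. The fallback avoids a π-allyl complex and fixes the alkene geometry before cyclisation. It sets out from 16: thionyl chloride in ether with 2,6-di-tert-butylpyridine converts the C5 alcohol, by internal collapse of the chlorosulfite with allylic shift, into the rearranged (E)-allylic chloride F1. Swern oxidation as in step 9 gives aldehyde F2, and the SnCl2-catalysed homologation with 22 gives chloro β-keto ester F3. Cs2CO3 and NaI in MeCN at high dilution then close the ring by SN2 alkylation of the β-keto ester, and the route is rejoined at 24.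

Step 15 (tethered enol ether). Deprotonation of the activated ketone may go toward C2 instead of C10, or the ring may resist the ring-trans C1=C10 bond. The fallback uses the C8 oxygen itself as the tether. It sets out from 27: PPTS and 4 Å MS in toluene at 60 °C dehydrate the transannular hemiketal to the bridged dihydrofuran F4, in which the endocyclic C1=C10 enol ether is the thermodynamically preferred isomer and again has C9 cis to oxygen. mCPBA with NaHCO3 in wet CH2Cl2 epoxidises C4=C5 and the enol ether on the same faces as in step 16, water opens the enol ether oxirane at C1 to the hydroxy hemiketal F5, and this opens to the diol, so the route is rejoined at 31.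

Step 7 (vinylogous aldol). The C8 stereocentre of the furan and the chiral catalyst may be mismatched, giving poor facial selectivity at C6. The fallback gives up control in the bond-forming event and recovers it by separation and recycling. It sets out from 15: BF3·OEt2 at −78 °C without chiral catalyst gives 16 together with adducts of the other C6 configuration, such as the C5,C6-bis-epimer F6, which are diastereomers because C8 is fixed and are separated by chromatography. DBU in CH2Cl2 returns F6 by retro-aldol cleavage to the butenolide silyl ether F7, which is silylated again to 15. The route is rejoined at 16.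

**Further compounds**

F1 | step 13 | (5R)-5-[(E)-3-chloro-2-methylprop-1-en-1-yl]-4-[(1S)-1-(tert-butyldimethylsilyloxy)-3-methyl-4-(triethylsilyloxy)butyl]-3-{[(4-methoxybenzyl)oxy]methyl}furan-2(5H)-one (6R in germacrane numbering) | ClC/C(C)=C/[C@H]1OC(=O)C(COCc2ccc(OC)cc2)=C1[C@@H](O[Si](C)(C)C(C)(C)C)CC(C)CO[Si](CC)(CC)CC
F2 | step 13 | C1 aldehyde from F1 | ClC/C(C)=C/[C@H]1OC(=O)C(COCc2ccc(OC)cc2)=C1[C@@H](O[Si](C)(C)C(C)(C)C)CC(C)C=O
F3 | step 13 | 2-(trimethylsilyl)ethyl β-keto ester from F2 | ClC/C(C)=C/[C@H]1OC(=O)C(COCc2ccc(OC)cc2)=C1[C@@H](O[Si](C)(C)C(C)(C)C)CC(C)C(=O)CC(=O)OCC[Si](C)(C)C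
F4 | step 15 | (4E,6R,8S)-1,8-epoxy-13-(4-methoxybenzyloxy)germacra-1(10),4,7(11)-trien-12,6-olide (bridged dihydrofuran) | O3[C@H]1C/C(C)=C3/CC/C(C)=C/[C@H]2OC(=O)C(COCc4ccc(OC)cc4)=C12
F5 | step 15 | 1,8-epoxy-1,10-dihydroxy hemiketal, closed form of 31 | O3[C@H]1C[C@@](C)(O)[C@]3(O)CC[C@@]2(C)O[C@@H]2[C@H]2OC(=O)C(COCc4ccc(OC)cc4)=C12
F6 | step 7 | (5R)-5-[(1S)-1-hydroxy-2-methylprop-2-en-1-yl] epimer of 16 | C=C(C)[C@H](O)[C@@H]1OC(=O)C(COCc2ccc(OC)cc2)=C1[C@@H](O[Si](C)(C)C(C)(C)C)CC(C)CO[Si](CC)(CC)CC
F7 | step 7 | triethylsilyl ether of 13 | O=C1OCC([C@@H](O[Si](C)(C)C(C)(C)C)CC(C)CO[Si](CC)(CC)CC)=C1COCc1ccc(OC)cc1
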